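The carbocyclic ring of the 5,6,7,8-tetrahydroquinoline (C4a, C5, C6, C7, C8, C8a) is treated as a latent 4,4-disubstituted cyclohex-2-enone: C8a is the carbonyl carbon, C4a=C5 the enone alkene and the quaternary C6 the γ-carbon. An amine-catalysed enantioselective Robinson annulation joins a racemic α-aryl aldehyde (C5, C6, aryl, amide chain) to a vinyl ketone bearing a 3,3-dimethoxypropyl arm (C7, C8, C8a, C4a, C4, C3, C2): Michael addition forms C6–C7 and sets C6, aldol condensation forms C4a–C5. Ammonia then closes the pyridine between C8a and C2, and the enone unsaturation slides into the new ring, leaving C5 as CH2 without a redox step.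

Key step: step 6

Assumption (chemistry): atom numbers are those of the tetrahydroquinoline in 14; the sense of induction in step 6 is taken from the hydrogen-bond-directed (E)-enamine model of proline-type catalysts, which calls for the D-proline-derived sulfonamide, and if the opposite sense were found its L-proline-derived enantiomer would be used with nothing else changed.

Step 1
Reactants: 1 2-chloro-N-methylethanamine hydrochloride
Product: 2 N-(2-chloroethyl)-N-methylacetamide
Conditions: AcCl, K2CO3, CH2Cl2/H2O, 0 °C
Reagents that add atoms: acetyl chloride, CC(=O)Cl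
Why: Schotten–Baumann N-acylation of the secondary amine as it is released from its salt should outrun aziridinium formation at 0 °C.

Step 2
Reactants: 3 (3,4-dimethoxyphenyl)acetonitrile; 2 N-(2-chloroethyl)-N-methylacetamide
Product: 4 N-[3-cyano-3-(3,4-dimethoxyphenyl)propyl]-N-methylacetamide (racemic)
Conditions: LiN(SiMe3)2, THF, −78 °C; then 2, NaI (cat.), −78 °C → rt
Reagents that add atoms: none
Why: The nitrile-stabilised benzylic carbanion should displace the primary chloride (iodide-assisted SN2 alkylation), mono-alkylation being favoured because the product is more hindered and less acidic; the new stereocentre is racemic, which is immaterial because it is erased in the enamine of step 6.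

Step 3
Reactants: 4 N-[3-cyano-3-(3,4-dimethoxyphenyl)propyl]-N-methylacetamide
Product: 5 N-[3-(3,4-dimethoxyphenyl)-4-oxobutyl]-N-methylacetamide (racemic)
Conditions: Raney Ni, NaH2PO2·H2O, pyridine/AcOH/H2O (2:1:1), 45 °C
Reagents that add atoms: water, O
Why: Nickel-catalysed transfer hydrogenation with hypophosphite should stop at the aldimine, which the aqueous acidic medium hydrolyses to the aldehyde (partial reduction of a nitrile), while the tertiary amide and the aryl ethers are untouched.

Step 4
Reactants: 6 4-chloro-1,1-dimethoxybutane; 7 acrolein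
Product: 9 7,7-dimethoxyhept-1-en-3-ol (racemic), via (4,4-dimethoxybutyl)magnesium chloride 8 (not isolated)
Conditions: Mg, I2 (cat.), THF, 50 °C; then 7, −78 → 0 °C; aq. NH4Cl
Reagents that add atoms: none
Why: Grignard formation from the primary chloride (the acetal is inert) and 1,2-addition to acrolein at low temperature should give the secondary allylic alcohol, whose racemic carbinol centre is oxidised away in step 5.

Step 5
Reactants: 9 7,7-dimethoxyhept-1-en-3-ol
Product: 10 7,7-dimethoxyhept-1-en-3-one
Conditions: Dess–Martin periodinane, pyridine, CH2Cl2, 0 °C → rt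
Reagents that add atoms: none
Why: Dess–Martin oxidation should convert the secondary allylic alcohol into the vinyl ketone under buffered, non-aqueous conditions that spare the dimethyl acetal; the enone is used at once to avoid polymerisation.

Step 6
Reactants: 5 N-[3-(3,4-dimethoxyphenyl)-4-oxobutyl]-N-methylacetamide; 10 7,7-dimethoxyhept-1-en-3-one
Product: 13 N-{2-[(1S)-1-(3,4-dimethoxyphenyl)-3-(3,3-dimethoxypropyl)-4-oxocyclohex-2-en-1-yl]ethyl}-N-methylacetamide, via ketoaldehyde Michael adduct 11 (not isolated), via aldol adduct 12 (not isolated)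
Conditions: (2R)-N-[(4-dodecylphenyl)sulfonyl]pyrrolidine-2-carboxamide (20 mol%), PhMe, rt; then KOH (0.3 equiv), MeOH, 0 °C → rt (same flask)
Reagents that add atoms: none
Why: The pyrrolidine nitrogen condenses with racemic 5 to the (E)-enamine (aryl anti to nitrogen), which erases the old stereocentre, and its fully substituted carbon C6 adds to the terminal carbon C7 of vinyl ketone 10, whose carbonyl is held by the acidic sulfonamide N–H; hydrolysis releases ketoaldehyde 11, and KOH then closes the ring by aldol addition of the C4a enolate to the aldehyde carbon C5 and dehydrates aldol 12 to enone 13. The closest known reaction type is the amine-catalysed enantioselective Robinson annulation (Michael addition, then intramolecular aldol condensation) of α-aryl-α-alkyl aldehydes with alkyl vinyl ketones to 4,4-disubstituted cyclohex-2-enones. The six-membered ring closes in the 6-(enolendo)-exo-trig mode. The only stereocentre that persists, C6, is set in the Michael step under catalyst control: in the s-trans (E)-enamine the enone is delivered to the face on the side of the carboxamide arm, which for the (2R)-catalyst should give (R)-11 and hence (S)-13, while the centres created at C4a and C5 in 12 disappear on dehydration. The step needs regioselective aldolisation, secured because the aldehyde has no α-hydrogen after the Michael step and only the C4a enolate can reach it through a six-membered ring (the C8 enolate would close a four-membered one), and it needs a single Michael addition, secured because the donor carbon becomes quaternary. The acetal and the tertiary amide should be inert to both stages.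

Step 7
Reactants: 13 N-{2-[(1S)-1-(3,4-dimethoxyphenyl)-3-(3,3-dimethoxypropyl)-4-oxocyclohex-2-en-1-yl]ethyl}-N-methylacetamide
Product: 14 N-{2-[(6R)-6-(3,4-dimethoxyphenyl)-5,6,7,8-tetrahydroquinolin-6-yl]ethyl}-N-methylacetamide
Conditions: NH4OAc (excess), AcOH/H2O (9:1), 80 °C
Reagents that add atoms: ammonium acetate, CC(=O)[O-].[NH4+]
Why: Acid should unveil the aldehyde C2, ammonia should condense with it and with the C8a ketone (pyridine synthesis from a 2-alkylidene-1,5-dicarbonyl compound), and prototropic shift of the C4a=C5 alkene into the ring, driven by aromatisation, should deliver the pyridine with C5 as CH2 and no oxidant; C6 is quaternary and cannot epimerise.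

Compound list
1 | 2-chloro-N-methylethanamine hydrochloride | CNCCCl.Cl | starting material
2 | N-(2-chloroethyl)-N-methylacetamide | CC(=O)N(C)CCCl | intermediate
3 | (3,4-dimethoxyphenyl)acetonitrile | COc1ccc(CC#N)cc1OC | starting material
4 | N-[3-cyano-3-(3,4-dimethoxyphenyl)propyl]-N-methylacetamide (racemic) | COc1ccc(C(C#N)CCN(C)C(C)=O)cc1OC | intermediate
5 | N-[3-(3,4-dimethoxyphenyl)-4-oxobutyl]-N-methylacetamide (racemic) | COc1ccc(C(C=O)CCN(C)C(C)=O)cc1OC | intermediate
6 | 4-chloro-1,1-dimethoxybutane | COC(OC)CCCCl | starting material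
7 | acrolein (prop-2-enal) | C=CC=O | starting material
8 | (4,4-dimethoxybutyl)magnesium chloride | COC(OC)CCC[Mg]Cl | intermediate (not isolated)
9 | 7,7-dimethoxyhept-1-en-3-ol (racemic) | C=CC(O)CCCC(OC)OC | intermediate
10 | 7,7-dimethoxyhept-1-en-3-one | C=CC(=O)CCCC(OC)OC | intermediate
11 | N-[(3R)-3-(3,4-dimethoxyphenyl)-3-formyl-10,10-dimethoxy-6-oxodecyl]-N-methylacetamide | COc1ccc([C@](C=O)(CCN(C)C(C)=O)CCC(=O)CCCC(OC)OC)cc1OC | intermediate (not isolated)
12 | N-{2-[(1R)-1-(3,4-dimethoxyphenyl)-3-(3,3-dimethoxypropyl)-2-hydroxy-4-oxocyclohexyl]ethyl}-N-methylacetamide (mixture of diastereomers at C2 and C3 of the ring) | COc1ccc([C@]2(CCN(C)C(C)=O)CCC(=O)C(CCC(OC)OC)C2O)cc1OC | intermediate (not isolated)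
13 | N-{2-[(1S)-1-(3,4-dimethoxyphenyl)-3-(3,3-dimethoxypropyl)-4-oxocyclohex-2-en-1-yl]ethyl}-N-methylacetamide | COc1ccc([C@]2(CCN(C)C(C)=O)CCC(=O)C(CCC(OC)OC)=C2)cc1OC | intermediate
14 | N-{2-[(6R)-6-(3,4-dimethoxyphenyl)-5,6,7,8-tetrahydroquinolin-6-yl]ethyl}-N-methylacetamide | COc1ccc([C@]2(CCN(C)C(C)=O)CCc3ncccc3C2)cc1OC | target

Total step count: 7. Longest linear sequence: 5 steps (steps 1, 2, 3, 6, 7).

Steps most likely to fail

Step 6. Enamine formation at the fully substituted α-carbon may be slow, the enamine geometry may equilibrate and give poor facial selectivity in the Michael addition, and the vinyl ketone may polymerise or sequester the catalyst. Fallback, setting out from 5 and 10 and coming back at 13: the annulation would be run without chiral information (KOH, MeOH, 0 °C → rt). It should pass through the racemic ketoaldehyde N-[3-(3,4-dimethoxyphenyl)-3-formyl-10,10-dimethoxy-6-oxodecyl]-N-methylacetamide F1 and the racemic aldol N-{2-[1-(3,4-dimethoxyphenyl)-3-(3,3-dimethoxypropyl)-2-hydroxy-4-oxocyclohexyl]ethyl}-N-methylacetamide F2 to the racemic enone N-{2-[1-(3,4-dimethoxyphenyl)-3-(3,3-dimethoxypropyl)-4-oxocyclohex-2-en-1-yl]ethyl}-N-methylacetamide F3. Preparative chromatography on a chiral stationary phase (amylose tris(3,5-dimethylphenylcarbamate), CO2/MeOH) should then separate 13 from its enantiomer N-{2-[(1R)-1-(3,4-dimethoxyphenyl)-3-(3,3-dimethoxypropyl)-4-oxocyclohex-2-en-1-yl]ethyl}-N-methylacetamide F4, which is set aside.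

Step 7. After acetal cleavage the free aldehyde may undergo intramolecular aldol addition from C8, ammonia may add reversibly at C5, or the double-bond shift into the ring may stall, all in competition with pyridine closure. Fallback, setting out from 13 and coming back at 14: hydrogenation of the enone alkene (H2, Pd/C, EtOAc) should give the saturated keto acetal N-{2-[(1R)-1-(3,4-dimethoxyphenyl)-3-(3,3-dimethoxypropyl)-4-oxocyclohexyl]ethyl}-N-methylacetamide F5 as a mixture of epimers at ring C3, which is of no consequence because that carbon becomes aromatic. Heating F5 with NH2OH·HCl in EtOH should give 14 by acetal cleavage, oxime formation, ring closure and loss of water, hydroxylamine supplying the oxidation level that the alkene no longer provides.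

Step 3. The aldimine may be reduced further to the primary amine and couple to secondary amines, or the hindered nitrile may react sluggishly. Fallback, setting out from 2 and coming back at 5: purchased methyl (3,4-dimethoxyphenyl)acetate F6 would be deprotonated (LiN(SiMe3)2, THF, −78 °C) and alkylated with 2 to give methyl 4-[acetyl(methyl)amino]-2-(3,4-dimethoxyphenyl)butanoate F7 (racemic). LiBH4 in THF should reduce the ester but not the tertiary amide, giving N-[3-(3,4-dimethoxyphenyl)-4-hydroxybutyl]-N-methylacetamide F8 (racemic), and Dess–Martin oxidation of F8 should give 5.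

Further compounds
F1 | step 6 | N-[3-(3,4-dimethoxyphenyl)-3-formyl-10,10-dimethoxy-6-oxodecyl]-N-methylacetamide (racemic) | COc1ccc(C(C=O)(CCN(C)C(C)=O)CCC(=O)CCCC(OC)OC)cc1OC
F2 | step 6 | N-{2-[1-(3,4-dimethoxyphenyl)-3-(3,3-dimethoxypropyl)-2-hydroxy-4-oxocyclohexyl]ethyl}-N-methylacetamide (racemic, mixture of diastereomers) | COc1ccc(C2(CCN(C)C(C)=O)CCC(=O)C(CCC(OC)OC)C2O)cc1OC
F3 | step 6 | N-{2-[1-(3,4-dimethoxyphenyl)-3-(3,3-dimethoxypropyl)-4-oxocyclohex-2-en-1-yl]ethyl}-N-methylacetamide (racemic) | COc1ccc(C2(CCN(C)C(C)=O)CCC(=O)C(CCC(OC)OC)=C2)cc1OC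
F4 | step 6 | N-{2-[(1R)-1-(3,4-dimethoxyphenyl)-3-(3,3-dimethoxypropyl)-4-oxocyclohex-2-en-1-yl]ethyl}-N-methylacetamide | COc1ccc([C@@]2(CCN(C)C(C)=O)CCC(=O)C(CCC(OC)OC)=C2)cc1OC
F5 | step 7 | N-{2-[(1R)-1-(3,4-dimethoxyphenyl)-3-(3,3-dimethoxypropyl)-4-oxocyclohexyl]ethyl}-N-methylacetamide (mixture of epimers at ring C3) | COc1ccc([C@]2(CCN(C)C(C)=O)CCC(=O)C(CCC(OC)OC)C2)cc1OC
F6 | step 3 | methyl (3,4-dimethoxyphenyl)acetate (purchased) | COC(=O)Cc1ccc(OC)c(OC)c1
F7 | step 3 | methyl 4-[acetyl(methyl)amino]-2-(3,4-dimethoxyphenyl)butanoate (racemic) | COC(=O)C(CCN(C)C(C)=O)c1ccc(OC)c(OC)c1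
F8 | step 3 | N-[3-(3,4-dimethoxyphenyl)-4-hydroxybutyl]-N-methylacetamide (racemic) | CC(=O)N(C)CCC(CO)c1ccc(OC)c(OC)c1
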